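The pitfall with a racemate is to expect a racemic product once it has reacted almost entirely, yet the two products of Saturday's run together read 98.6 % of the charge at 20.0 h with something odd: left-handed substrate is half of what was charged, and the left-handed product stands at 63.3 % of that charge, more than the left-handed substrate charged.

| flask | left-handed substrate | right-handed substrate | partner | free catalyst | racemization catalyst | remark | time |
|---|---|---|---|---|---|---|---|
| Saturday's | 0.067 M | 0.067 M | 0.20 M | 18 mM | 10 mM | run made earlier |  |
| Wednesday's | 0.15 M | 0.15 M | 0.20 M | 18 mM | 10 mM | run made earlier |  |
| flask | 0.10 M | 0.10 M | 0.200 M | 18 mM | 10 mM |  | 30 h |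

| run | time / h | left-handed product / % | right-handed product / % |
|---|---|---|---|
| Saturday's | 1.33 | 51.7 | 29.4 |
| Saturday's | 3.00 | 60.0 | 33.0 |
| Saturday's | 8.00 | 62.9 | 36.4 |
| Saturday's | 20.0 | 63.3 | 35.3 |
| Wednesday's | 1.33 | 38.6 | 20.5 |
| Wednesday's | 3.00 | 41.4 | 23.4 |
| Wednesday's | 8.00 | 39.9 | 23.7 |
| Wednesday's | 20.0 | 41.7 | 22.5 |

(readings scatter by 1 percentage point)

1. left-handed product and right-handed product together, in percent of the left-handed substrate and right-handed substrate charged together, at 30 h
2. excess of left-handed product over right-handed product in the product at 30 h
3. whether the exchange between left-handed substrate and right-handed substrate keeps pace with the reaction: how far the product's excess at 30 h gets from its value without exchange to its value with instant exchange (above 80 % keeps pace, below 20 % hardly takes part, else lags behind)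

- free catalyst is single-handed; left-handed substrate and right-handed substrate are mirror images of each other, charged as a racemate, each of them at the stated concentration
- the numbers in the tables scatter with a standard deviation of 1 percentage point
- reactions considered so far: partner + free catalyst + left-handed substrate -> free catalyst + left-handed product; 2 partner -> homo dimer; 2 free catalyst <-> resting dimer; partner + free catalyst + right-handed substrate -> free catalyst + right-handed product; left-handed substrate + racemization catalyst <-> right-handed substrate + racemization catalyst; free catalyst -> spent catalyst
- an excess is below zero if the other one leads

Those two numbers go together if right-handed substrate turns into left-handed substrate during the run. Saturday's excess of left-handed over right-handed product reads 27.5 % at 1.33 h and 28.4 % at 20.0 h. That difference of 0.9 percentage points compares with a scatter of 1 point on each reading, so I replace the curve by its mean and pool the readings of both runs: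

left-handed product, summed: 399.5 %

right-handed product, summed: 224.2 %

difference over total: 28.1 %

I call this the mean product excess, the share of the product by which the left-handed form leads; it goes with a ratio of the two products of 1.78 as read, a ratio that equals the selectivity factor if the exchange is instant. The flask's 0.10 M of each substrate lies between Saturday's 0.067 M and Wednesday's 0.15 M, with the same charges of partner and both catalysts, so I commit to an excess of about 28.1 % at 30 h.

The forecast gives 91 % (85 % to 96 %) of the charge as the two products together and an excess of 28 % (25 % to 31 %), and says the exchange keeps pace, noting of the excess that “it holds at 28% on Wednesday, so the exchange keeps pace”.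

The flask gives 90.1 % of the charge as the two products together, with an excess of 28.2 %, and its exchange keeps pace, as the forecast said.

    partner + free catalyst + left-handed substrate → free catalyst + left-handed product (k = 0.382 M⁻² s⁻¹)
    2 partner → homo dimer (k = 8.91 × 10⁻⁵ M⁻¹ s⁻¹)
    2 free catalyst ⇌ resting dimer, settled at all times (K = 29.9 M⁻¹)
    partner + free catalyst + right-handed substrate → free catalyst + right-handed product (k = 0.204 M⁻² s⁻¹)
    left-handed substrate + racemization catalyst ⇌ right-handed substrate + racemization catalyst, rate k5*[racemization catalyst]*[left-handed substrate] forward; the back reaction follows from the equilibrium constant (k = 0.166 M⁻¹ s⁻¹)
    free catalyst → spent catalyst (k = 8.15 × 10⁻⁵ s⁻¹)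

The mean product excess splits the flask's 90.1 % into 57.7 % left-handed and 32.4 % right-handed product, and the flask holds 57.8 % and 32.3 %. The same flask charged with 0.080 M of partner reaches 39.5 %, which the same excess splits into 25.3 % and 14.2 %, and that flask holds 25.6 % and 13.9 %. In the flask, the exchange alone relaxes the two substrates with a half-life of 0.0580 h at 30.0 h, both ways together, with the racemization catalyst at 100 % of its charge then as at 3.00 h, while left-handed substrate has a half-life of 0.47 h at 0.382 h by its turning into left-handed product, 8.10 times longer. The product's excess gets 90 % of the way from its value without exchange to its value with instant exchange.

(The earlier runs and the new flask were generated by integration with made-up constants; the scatter is artificial.)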